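**Retrosynthetic overview**

- The key disconnection is the allylic C–O bond at the carbinol carbon: the target ⇐ (deprotection; C=O → C=CH2) ⇐ an α'-benzoyloxy ketone.
- That C–O bond is made by amine-catalysed α'-benzoyloxylation of a racemic, epimerisable 2-(arylmethyl)-3,3-dimethylcyclohexanone with dynamic kinetic resolution, which sets both cyclohexane stereocentres in one step.
- The Ar–CH2 bond comes from nickel-catalysed reductive conjugate addition of a 6-iodoluteolin tris-silyl ether to 3,3-dimethyl-2-methylidenecyclohexanone.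
- Building blocks: luteolin (iodinated at C6 under direction of the free 5-OH) and 3-methylcyclohex-2-en-1-one (methyl conjugate addition, then Mannich methylenation).
- Ring order: no ring is built; rings A, C and B come intact from luteolin and the carbocycle from the enone.

Assumption: luteolin and 3-methylcyclohex-2-en-1-one count as cheap commercial materials; 1' and 3' denote the cyclohexane carbons bearing CH2Ar and O; the cinchona amine in step 5 is the pseudoenantiomer that gives (S)-2-(benzoyloxy)cyclohexanone from cyclohexanone, written here as the quinine-derived amine and swapped for the quinidine-derived one if a model run shows the opposite sense.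

**Route**

Step 1
Reactants: 1 3-methylcyclohex-2-en-1-one
Product: 5 3,3-dimethyl-2-methylidenecyclohexan-1-one, via magnesium enolate 2 (not isolated), via Mannich base 3 (not isolated), via ammonium iodide 4 (not isolated)
Conditions: MeMgBr, CuBr·SMe2 (5 mol%), THF, −30 °C; then CH2=NMe2+ I−, −30 °C → rt; then MeI, rt; then aq NaHCO3/CH2Cl2, rt
Reagents that add atoms: methylmagnesium bromide C[Mg]Br; dimethylmethylideneammonium iodide (Eschenmoser's salt) C=[N+](C)C.[I-]
Why: Copper-catalysed 1,4-addition of MeMgBr gives the regiodefined enolate 2, which is aminomethylated at C2 by Eschenmoser's salt (Mannich reaction), and N-methylation followed by Hofmann-type β-elimination of trimethylamine unveils the exocyclic enone; no stereocentre survives.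

Step 2
Reactants: 6 luteolin
Product: 7 7,3',4'-tri-O-TBS-luteolin
Conditions: TBSCl (3.3 equiv), imidazole, DMF, 0 °C → rt
Reagents that add atoms: tert-butyldimethylsilyl chloride CC(C)(C)[Si](C)(C)Cl
Why: Phenol silylation in which the three free phenols react while 5-OH, locked in a hydrogen bond to the C4 carbonyl, stays free.

Step 3
Reactants: 7 7,3',4'-tri-O-TBS-luteolin
Product: 8 6-iodo-7,3',4'-tri-O-TBS-luteolin
Conditions: BnMe3N+ ICl2− (1.1 equiv), CaCO3, CH2Cl2–MeOH (5:2), rt
Reagents that add atoms: benzyltrimethylammonium dichloroiodate C[N+](C)(C)Cc1ccccc1.Cl[I-]Cl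
Why: Electrophilic aromatic iodination in which the dichloroiodate reagent attacks ortho to the free, chelated 5-OH, i.e. C6 of ring A (C8 is attacked only when 5-OH is capped), and leaves the deactivated ring B alone.

Step 4
Reactants: 8 6-iodo-7,3',4'-tri-O-TBS-luteolin; 5 3,3-dimethyl-2-methylidenecyclohexan-1-one
Product: 11 racemic 6-[(2,2-dimethyl-6-oxocyclohexyl)methyl]-7,3',4'-tri-O-TBS-luteolin, via silyl ether 9 (not isolated), via silyl enol ether 10 (not isolated)
Conditions: BSA (1.2 equiv), DMF, rt; then 5 (2 equiv), NiCl2(dme) (10 mol%), neocuproine (10 mol%), Mn powder (3 equiv), Me3SiCl (2.5 equiv), DMF, 40 °C; aq NH4Cl work-up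
Reagents that add atoms: none
Why: Nickel-catalysed reductive conjugate addition of an aryl halide to an enone with a chlorosilane and Mn as reductant (5-OH is first capped in situ as its trimethylsilyl ether to avoid protodeiodination) delivers the aryl group to the unhindered exocyclic CH2 terminus to give silyl enol ether 10, hydrolysed on work-up, and the new α-stereocentre is deliberately left racemic because step 5 corrects it.

Step 5
Reactants: 11 racemic 6-[(2,2-dimethyl-6-oxocyclohexyl)methyl]-7,3',4'-tri-O-TBS-luteolin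
Product: 12 (1S,3S)-3-[(7,3',4'-tri-O-TBS-luteolin-6-yl)methyl]-4,4-dimethyl-2-oxocyclohexyl benzoate
Conditions: 9-amino(9-deoxy)epi-quinine (20 mol%), Cl3CCO2H (40 mol%), (PhCO2)2 (1.5 equiv), BHT (10 mol%), THF, 40 °C, 72 h
Reagents that add atoms: dibenzoyl peroxide O=C(OOC(=O)c1ccccc1)c1ccccc1
Why: Proposed new method: a dynamic kinetic resolution in a primary-amine-catalysed α'-benzoyloxylation, in which the cinchona amine forms the less substituted enamine on the CH2 side of 11, allylic 1,3-strain and the flanking gem-dimethyl group push the C1' side chain axial so that benzoyl peroxide (held by the protonated quinuclidine) reaches C3' on the face anti to it (trans), only the (1'S) enantiomer has that face left open by the catalyst, and the mismatched enantiomer is recycled through acid/amine-promoted imine–enamine tautomerism at C1' (oxygenation there is blocked by the neighbouring quaternary carbon), so one C–O bond formation sets both stereocentres; the closest known reaction types are the cinchona-primary-amine-catalysed α-benzoyloxylation of simple cyclic ketones with benzoyl peroxide and the trans-selective alkylation of enamines of 2-substituted cyclohexanones.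

Step 6
Reactants: 12 (1S,3S)-3-[(7,3',4'-tri-O-TBS-luteolin-6-yl)methyl]-4,4-dimethyl-2-oxocyclohexyl benzoate
Product: 13 (1S,3S)-3-[(7,3',4'-tri-O-TBS-luteolin-6-yl)methyl]-4,4-dimethyl-2-methylidenecyclohexyl benzoate
Conditions: Zn, CH2Br2, TiCl4 (reagent pre-formed in THF, 5 °C), then 12 in CH2Cl2, 0 °C → rt; aq NaHCO3 quench
Reagents that add atoms: dibromomethane BrCBr
Why: Takai–Lombardo methylenation, whose non-basic gem-dizinc/titanium reagent methylenates hindered enolisable ketones without epimerising the α-centres and leaves the benzoate, the silyl ethers and the vinylogous-ester carbonyl of ring C alone, so both stereocentres are carried over unchanged.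

Step 7
Reactants: 13 (1S,3S)-3-[(7,3',4'-tri-O-TBS-luteolin-6-yl)methyl]-4,4-dimethyl-2-methylidenecyclohexyl benzoate
Product: 14 target
Conditions: K2CO3 (6 equiv), degassed MeOH, rt, Ar; pH 6 phosphate buffer work-up
Reagents that add atoms: none
Why: Base-mediated methanolysis (transesterification of the benzoate and cleavage of the three aryl silyl ethers) under acid-free conditions avoids cyclisation of the 5- or 7-OH onto the exocyclic alkene and touches no stereocentre.

**Compound list**

1 | 3-methylcyclohex-2-en-1-one | CC1=CC(=O)CCC1 | starting material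
2 | bromomagnesium 3,3-dimethylcyclohex-1-en-1-olate | Br[Mg]OC1=CC(C)(C)CCC1 | intermediate
3 | 2-[(dimethylamino)methyl]-3,3-dimethylcyclohexan-1-one (racemic) | CN(C)CC1C(=O)CCCC1(C)C | intermediate
4 | [(2,2-dimethyl-6-oxocyclohexyl)methyl]trimethylammonium iodide (racemic) | C[N+](C)(C)CC1C(=O)CCCC1(C)C.[I-] | intermediate
5 | 3,3-dimethyl-2-methylidenecyclohexan-1-one | C=C1C(=O)CCCC1(C)C | intermediate
6 | luteolin, 2-(3,4-dihydroxyphenyl)-5,7-dihydroxy-4H-chromen-4-one | O=c1cc(-c2ccc(O)c(O)c2)oc2cc(O)cc(O)c12 | starting material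
7 | 2-[3,4-bis(tert-butyldimethylsilyloxy)phenyl]-7-(tert-butyldimethylsilyloxy)-5-hydroxy-4H-chromen-4-one | O=c1cc(-c2ccc(O[Si](C)(C)C(C)(C)C)c(O[Si](C)(C)C(C)(C)C)c2)oc2cc(O[Si](C)(C)C(C)(C)C)cc(O)c12 | intermediate
8 | 2-[3,4-bis(tert-butyldimethylsilyloxy)phenyl]-7-(tert-butyldimethylsilyloxy)-5-hydroxy-6-iodo-4H-chromen-4-one | O=c1cc(-c2ccc(O[Si](C)(C)C(C)(C)C)c(O[Si](C)(C)C(C)(C)C)c2)oc2cc(O[Si](C)(C)C(C)(C)C)c(I)c(O)c12 | intermediate
9 | 5-O-trimethylsilyl ether of 8 | O=c1cc(-c2ccc(O[Si](C)(C)C(C)(C)C)c(O[Si](C)(C)C(C)(C)C)c2)oc2cc(O[Si](C)(C)C(C)(C)C)c(I)c(O[Si](C)(C)C)c12 | intermediate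
10 | 6-{[6,6-dimethyl-2-(trimethylsilyloxy)cyclohex-1-en-1-yl]methyl}-5-O-trimethylsilyl-7,3',4'-tri-O-TBS-luteolin | C[Si](C)(C)OC1=C(Cc2c(O[Si](C)(C)C(C)(C)C)cc3oc(-c4ccc(O[Si](C)(C)C(C)(C)C)c(O[Si](C)(C)C(C)(C)C)c4)cc(=O)c3c2O[Si](C)(C)C)C(C)(C)CCC1 | intermediate
11 | 2-[3,4-bis(tert-butyldimethylsilyloxy)phenyl]-7-(tert-butyldimethylsilyloxy)-6-[(2,2-dimethyl-6-oxocyclohexyl)methyl]-5-hydroxy-4H-chromen-4-one (racemic) | O=C1CCCC(C)(C)C1Cc1c(O[Si](C)(C)C(C)(C)C)cc2oc(-c3ccc(O[Si](C)(C)C(C)(C)C)c(O[Si](C)(C)C(C)(C)C)c3)cc(=O)c2c1O | intermediate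
12 | (1S,3S)-3-({2-[3,4-bis(tert-butyldimethylsilyloxy)phenyl]-7-(tert-butyldimethylsilyloxy)-5-hydroxy-4-oxo-4H-chromen-6-yl}methyl)-4,4-dimethyl-2-oxocyclohexyl benzoate | O=C1[C@@H](Cc2c(O[Si](C)(C)C(C)(C)C)cc3oc(-c4ccc(O[Si](C)(C)C(C)(C)C)c(O[Si](C)(C)C(C)(C)C)c4)cc(=O)c3c2O)C(C)(C)CC[C@@H]1OC(=O)c1ccccc1 | intermediate
13 | (1S,3S)-3-({2-[3,4-bis(tert-butyldimethylsilyloxy)phenyl]-7-(tert-butyldimethylsilyloxy)-5-hydroxy-4-oxo-4H-chromen-6-yl}methyl)-4,4-dimethyl-2-methylidenecyclohexyl benzoate | C=C1[C@@H](Cc2c(O[Si](C)(C)C(C)(C)C)cc3oc(-c4ccc(O[Si](C)(C)C(C)(C)C)c(O[Si](C)(C)C(C)(C)C)c4)cc(=O)c3c2O)C(C)(C)CC[C@@H]1OC(=O)c1ccccc1 | intermediate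
14 | 2-(3,4-dihydroxyphenyl)-5,7-dihydroxy-6-{[(1S,3S)-3-hydroxy-6,6-dimethyl-2-methylidenecyclohexyl]methyl}-4H-chromen-4-one (OH trans to the CH2Ar group) | C=C1[C@@H](Cc2c(O)cc3oc(-c4ccc(O)c(O)c4)cc(=O)c3c2O)C(C)(C)CC[C@@H]1O | target

**Step count and risks**

Total steps: 7. Longest linear sequence: 6 steps (6 → 7 → 8 → 11 → 12 → 13 → 14); the enone branch (1 → 5) adds one step.

Steps most likely to fail:

1. Step 5 (the new step). Racemisation at C1' next to the quaternary carbon may be too slow, or the product may epimerise at either α-centre. The fallback uses known chemistry and sets out from 11. Takai–Lombardo methylenation (Zn, CH2Br2, TiCl4) gives racemic 6-[(2,2-dimethyl-6-methylidenecyclohexyl)methyl]-7,3',4'-tri-O-TBS-luteolin F3. SeO2 (0.5 equiv)/tBuOOH in CH2Cl2 (ene reaction then [2,3]-shift, oxygen delivered axially and anti to the side chain) gives the racemic trans allylic alcohol 6-[(3-hydroxy-6,6-dimethyl-2-methylidenecyclohexyl)methyl]-7,3',4'-tri-O-TBS-luteolin F4. Lipase-catalysed acetylation (Amano lipase PS, vinyl acetate, MTBE) converts the (1R,3R) enantiomer into the (1R,3R)-acetate F5 and leaves the (1S,3S) enantiomer of F4, the slow one by the usual empirical rule for lipases. This is separated and desilylated with K2CO3/MeOH as in step 7, coming back to the route at 14.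

2. Step 4. The aryl iodide is flanked by two ortho oxygen substituents and may couple sluggishly or simply be reduced. The fallback sets out from 5. Copper-catalysed conjugate borylation (B2pin2, CuCl, NaOtBu, Xantphos, MeOH/THF) gives 3,3-dimethyl-2-[(4,4,5,5-tetramethyl-1,3,2-dioxaborolan-2-yl)methyl]cyclohexan-1-one F1. KHF2 in aqueous MeOH gives potassium trifluoro[(2,2-dimethyl-6-oxocyclohexyl)methyl]borate F2. Suzuki–Miyaura coupling of F2 with 8 (Pd(OAc)2, RuPhos, K2CO3, toluene/H2O, 85 °C; any unmasked phenol is re-silylated with TBSCl/imidazole) comes back to the route at 11.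

3. Step 6. The ketone is hindered on both sides and carries an α-acyloxy group and a free chelated phenol, so methylenation may stall. The fallback sets out from 12 and is a Peterson olefination. Me3SiCH2Li/CeCl3 (2.2 equiv, THF, −78 °C) adds to the ketone faster than to the benzoate and gives the β-hydroxysilane (1S,3S)-3-[(7,3',4'-tri-O-TBS-luteolin-6-yl)methyl]-2-hydroxy-4,4-dimethyl-2-[(trimethylsilyl)methyl]cyclohexyl benzoate F6. Brief treatment with BF3·OEt2 (CH2Cl2, −78 °C) eliminates it to the methylidene compound, coming back to the route at 13.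

**Further compounds**

F1 | step 4 | 3,3-dimethyl-2-[(4,4,5,5-tetramethyl-1,3,2-dioxaborolan-2-yl)methyl]cyclohexan-1-one (racemic) | O=C1CCCC(C)(C)C1CB1OC(C)(C)C(C)(C)O1
F2 | step 4 | potassium trifluoro[(2,2-dimethyl-6-oxocyclohexyl)methyl]borate (racemic) | O=C1CCCC(C)(C)C1C[B-](F)(F)F.[K+]
F3 | step 5 | 6-[(2,2-dimethyl-6-methylidenecyclohexyl)methyl]-7,3',4'-tri-O-TBS-luteolin (racemic) | C=C1CCCC(C)(C)C1Cc1c(O[Si](C)(C)C(C)(C)C)cc2oc(-c3ccc(O[Si](C)(C)C(C)(C)C)c(O[Si](C)(C)C(C)(C)C)c3)cc(=O)c2c1O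
F4 | step 5 | 6-{[(1S,3S)-3-hydroxy-6,6-dimethyl-2-methylidenecyclohexyl]methyl}-7,3',4'-tri-O-TBS-luteolin (formed as the trans racemate; the enantiomer drawn is the one recovered from the resolution) | C=C1[C@@H](Cc2c(O[Si](C)(C)C(C)(C)C)cc3oc(-c4ccc(O[Si](C)(C)C(C)(C)C)c(O[Si](C)(C)C(C)(C)C)c4)cc(=O)c3c2O)C(C)(C)CC[C@@H]1O
F5 | step 5 | (1R,3R)-3-[(7,3',4'-tri-O-TBS-luteolin-6-yl)methyl]-4,4-dimethyl-2-methylidenecyclohexyl acetate | C=C1[C@H](Cc2c(O[Si](C)(C)C(C)(C)C)cc3oc(-c4ccc(O[Si](C)(C)C(C)(C)C)c(O[Si](C)(C)C(C)(C)C)c4)cc(=O)c3c2O)C(C)(C)CC[C@H]1OC(C)=O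
F6 | step 6 | (1S,3S)-3-[(7,3',4'-tri-O-TBS-luteolin-6-yl)methyl]-2-hydroxy-4,4-dimethyl-2-[(trimethylsilyl)methyl]cyclohexyl benzoate (mixture at C2) | C[Si](C)(C)CC1(O)[C@@H](Cc2c(O[Si](C)(C)C(C)(C)C)cc3oc(-c4ccc(O[Si](C)(C)C(C)(C)C)c(O[Si](C)(C)C(C)(C)C)c4)cc(=O)c3c2O)C(C)(C)CC[C@@H]1OC(=O)c1ccccc1
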